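The leftover was what you asked me about: 61.5% of the electrophile still stood after 30.0 h of the dawn run, you had charged 0.900 equivalents of nucleophile, and your hunch was that the nucleophile would go on to consume that electrophile.

in all of them: electrophile 0.014 M; nucleophile 0.0126 M
- dawn: the very flask that is asked about, followed so far
- flask: time 3.0 d

- dawn (time / h: electrophile / %, target / %): 5.00: 78.8, 21.7; 10.0: 69.9, 28.5; 15.0: 65.4, 33.4; 20.0: 63.9, 35.5; 25.0: 63.3, 37.5; 30.0: 61.5, 38.3

(scatter of a reading: 0.5 percentage points)

- the earlier runs do not show how much of nucleophile is bound; that part of a forecast is a guess

1. part of the electrophile that has reacted at 3.0 d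
2. share of the unused nucleophile that is free and not bound as protonated nucleophile, at 3.0 d

I did not share the hunch. The target had gained 21.7% in the first 5.00 h of the dawn run but 2.8 percentage points in the last 10.0 h, while electrophile and target still added up to 99.8%, so the flask was stalling with no visible loss. I read this as each coupling setting free acid that took up a second nucleophile, and I kept 45.0% as the two-for-one ceiling: the part of the electrophile that can react if each turn spends two nucleophile, with the nucleophile as limiting reagent (0.0126 M against 0.0280 M needed). The forecast for this flask stood under that ceiling at 42% reacted, between 39.5% and 44.5%, and gave 14% of the unused nucleophile free, between 5% and 35%, the second being a guess, on the ground that the acid “ties up a second nucleophile”.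

The flask gave 39.8% reacted, inside the forecast's range, and 1.44% of the unused nucleophile free, 13 points under the forecast.

    electrophile + nucleophile → acid set free + target (k = 5.90 /M/h)
    nucleophile + acid set free ⇌ protonated nucleophile, settled at all times (K = 3.50 × 10⁵ /M)
    acid set free + target → side product (k = 5.30 /M/h)
    2 nucleophile → self-condensation product (k = 1.90 /M/h)

The flask stood 5.2 points under the ceiling with 8.75 × 10⁻⁴ M of self-condensation product in it at 3.00 d, made from nucleophile two at a time. For the neighbour flask charged with 0.024 M of electrophile, the ceiling came to 26.2%, and that flask had reacted 25.5% at 3.0 d.

(The runs were generated by integration on assumed constants.)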